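**Numbering used throughout.** Guaiane numbering: ring A is the five-membered ring C1–C5, ring B the seven-membered ring C1, C5–C10. C11–C13 are the isopropyl carbons on C7, C14 is the methyl on C10 and C15 the methyl on C4. Compound numbers 1–28 are those of the steps and the compound list.

## Analysis of the target

Target 28 is the 3,4-dimethoxybenzoate of a trans-fused hydroazulene (guaiane) alcohol with seven stereocenters: C1, C3, C4, C5, C7, C8 and C10 (1R,3R,4S,5S,7R,8R,10S). Drawn flat, H-5, the C15 methyl, the C7 isopropyl group, the C8 ester oxygen and the C10 hydroxyl lie on one face, and H-1, the C14 methyl and the epoxide oxygen on the other. The ester is therefore cis to the isopropyl group and cis-1,3 to the tertiary hydroxyl, while the epoxide sits opposite all the oxygen on ring B. The trisubstituted C3–C4 epoxide does not tolerate acid or hydride, the tertiary C10 alcohol eliminates easily, and the aryl ester does not survive hydride or strong base, so these three groups have to come late and in that order of sensitivity. The difficulties are the trans ring fusion, the relay of configuration between ring A and the three stereocenters of ring B, and the face of the final epoxidation. The strategy rests on one feature: C1 and C5 carry the C10 and C6 branches trans on ring A, and C4 is at a carbonyl-derived oxidation level. That is the pattern of a 2,3-trans-disubstituted cyclopentanone, made by conjugate addition at C1 and enolate capture at C5.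

## Retrosynthetic reasoning

28 to 27. The C3–O and C4–O bonds are cut first, because the epoxide is the most fragile group and the C3=C4 alkene of 27 is inert to everything that precedes it. The forward reaction must oxidise the trisubstituted alkene on the face of H-1 without touching the ester or the tertiary alcohol.

27 to 25 and 26. The ester C–O bond is cut next. Diol 25 has one secondary and one tertiary hydroxyl, so acylation with acid chloride 26 needs no protecting group, and the base-labile ester is kept out of all hydride and enolate chemistry.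

25 to 24 to 23. The C10–O bond is traced to the exocyclic alkene C10=C14 of dienol 23. The C8 hydroxyl is homoallylic to this alkene and on the face where the new oxygen is needed, so a hydroxyl-directed epoxidation (24) followed by hydride opening at C14 turns the C8 configuration into the C10 configuration. Cutting here rather than adding a methyl nucleophile to a C10 ketone avoids an uncontrolled addition to a seven-membered ketone.

23 to 22 to 21 to 19 to 18. The C4–C15 bond is cut to enol triflate 21 and from there to ketone 18 (protected as 19). The C4 carbonyl is what remains of the enone, and kinetic enolisation toward C3 places the double bond exactly where the epoxide will be, so this one carbonyl serves as the enolate source in the key step and then as the origin of C15 and C3=C4.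

18 to 17. Ring B is opened at C8–C9. In the forward sense the C8 aldehyde of 17 is attacked by the terminal carbon of the isopropenyl group with transfer of a C14 hydrogen (type 2 carbonyl-ene). This single bond formation closes the ring, creates the C8 carbinol and moves the alkene to C10=C14, the position the directed epoxidation needs. No other bond of ring B offers this.

17 to 16 to 15 to 14 to 13. These are adjustments only: the C8 oxygen is unmasked and oxidised, and the C6 hydroxyl left by the aldol is removed by radical deoxygenation via thiocarbonate 14, so its configuration never matters.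

13 to 11, 10 and 8. The C1–C10 and C5–C6 bonds are cut together. Conjugate addition of 10 to 11 and aldol capture of enolate 12 by 8 bring in every carbon of the target except C15, fix C1 by catalyst control and C5 by the trans rule of enolate trapping, and leave the two handles (isopropenyl and C4 ketone) that the later steps use. This is the disconnection the whole route is built on.

8 to 7 to 6 to 5 to 3 to 1 and 2; 10 to 9. The lone stereocenter of 8 (C7) is set by auxiliary-controlled hydroxymethylation of imide 3, made from 1 and 2. Silylation, reductive removal of the auxiliary and oxidation give 8 in five steps, and 10 comes from 9 in one. The precursors are thus reached by routine chemistry and the risk is concentrated in the coupling.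

## Alternatives that were turned down

Alternative 1: Ring B is cut at C9–C10. The substrate is bromo diketone A1, in which ring A already has C3=C4 and C15, C1 carries an acetyl group (C10, C14) and C5 carries the chain C6–C7–C8(=O)–C9H2Br. SmI2 (divalent samarium) would reduce the C9–Br bond, and the samarium enolate of the C8 ketone would add to the acetyl carbonyl to give hydroxy ketone A2.
- For: the ring closure itself delivers the C10 carbinol and the C8 oxygen, the ring A alkene is already in place, and a chelation-controlled reduction of A2 should give the cis-1,3-diol. Only about three steps would follow, against eight after ring closure in the chosen route; on this point the alternative is stronger.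
- Against: A1 has two centers next to carbonyl groups (C1 and C7) that can epimerise, and the trans relation at C1/C5 has to be built separately. The C10 configuration depends on which face of a freely rotating acetyl group is attacked in a seven-membered transition state. A2 is a β-hydroxy ketone that can revert or dehydrate.
- Comparison: the chosen route needs more steps after the ring is formed, but it relays C10 from C8 through a covalently directed reaction and reaches its cyclisation substrate from three simple pieces in one operation.

Alternative 2: Ring A is annulated and ring B enlarged in one cationic cascade, cutting C2–C3 and C1–C5. The substrate is cyclohexane A3 (C5–C10), which carries a vinyl group (C1=C2) and a silyloxy group on C10 and a side chain on C5 ending in the dibenzyl acetal carbon C3. SnCl4 would ionise the acetal, C2 would attack the oxocarbenium carbon, and the C1 cation would be quenched by a 1,2-shift of C5 from C10 to C1, giving ketone A4.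
- For: both rings and the ring-fusion centers come from one stereospecific event without a chiral catalyst, and the C10 ketone allows the carbinol to be made in a single methyl addition, which is shorter than the two-step relay used here.
- Against: A3 is a cyclohexane with four stereocenters plus a side-chain center and needs a long synthesis of its own. The suprafacial shift tends to give the cis-fused ketone, so the trans fusion of A4 would depend on equilibration at C1. The C3 benzyloxy and C4 methyl groups must then be turned regioselectively into the C3=C4 alkene, and the methyl addition to C10 has no built-in facial control.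
- Comparison: overall it would be longer and has more unresolved selectivity questions than the chosen route, whose ring fusion is set kinetically and whose C3=C4 alkene is placed by enolate regiochemistry.

Alternative 3: Ring A is formed by a [3+2] cycloaddition, cutting C4–C5 and C1–C2. The partners are cycloheptenone A5 (C10 carbonyl, C1=C5 alkene, C7 and C8 already substituted) and trimethylenemethane donor A6. With Pd(OAc)2 and P(OiPr)3 (zerovalent palladium formed in situ), the methyl-bearing terminus would bond to C5 and the ring would close on C1 to give A7.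
- For: it is the most convergent way to ring A, both fusion bonds form in one step, and the C10 ketone is again ready for direct methyl addition; on convergence of the ring construction it is stronger than the chosen route.
- Against: A7 carries an extra carbon (the methylidene on C3) that has to be cleaved, after which a C3 ketone must be converted regioselectively into the C3=C4 alkene. Stepwise addition to a cyclic enone gives a fusion that again relies on epimerisation at C1. Facial selection is governed only by the distant C7 and C8 substituents of A5, which itself needs a multistep enantioselective synthesis.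
- Comparison: the chosen route builds ring A from an achiral enone with no atom to discard and lets the C4 carbonyl place the alkene directly.

Key step: step 7

Remark on the chemistry: aldol adduct 13 is drawn as one C6 epimer, both epimers converge at 15. The antipode of the ferrocenyl diphosphine that gives the 3R ketone is the one used, both antipodes being accessible.

## Route

Step 1
Reactants: 1 (S)-4-benzyloxazolidin-2-one; 2 3-methylbutanoyl chloride (isovaleryl chloride)
Product: 3 (S)-4-benzyl-3-(3-methylbutanoyl)oxazolidin-2-one
Conditions: n-BuLi, THF, −78 °C; then 2, −78 to 0 °C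
Reagents that add atoms: none
Why: N-acylation of the lithiated oxazolidinone by the acid chloride (Evans imide formation); no stereocenter is created.

Step 2
Reactants: 3 (S)-4-benzyl-3-(3-methylbutanoyl)oxazolidin-2-one
Product: 5 (S)-4-benzyl-3-[(R)-2-(hydroxymethyl)-3-methylbutanoyl]oxazolidin-2-one, via Cl3Ti (Z)-enolate 4 (not isolated)
Conditions: TiCl4, i-Pr2NEt, CH2Cl2, 0 °C; then 1,3,5-trioxane, TiCl4, 0 °C; aq. NH4Cl
Reagents that add atoms: 1,3,5-trioxane, C1OCOCO1
Why: Soft enolisation gives the chelated (Z)-enolate, and the TiCl4-activated formaldehyde equivalent adds to the face opposite the benzyl group (auxiliary-controlled titanium-enolate hydroxymethylation, same sense as the Evans alkylations), which sets C7 as R.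

Step 3
Reactants: 5 (S)-4-benzyl-3-[(R)-2-(hydroxymethyl)-3-methylbutanoyl]oxazolidin-2-one
Product: 6 (S)-4-benzyl-3-[(R)-2-{[(tert-butyldimethylsilyl)oxy]methyl}-3-methylbutanoyl]oxazolidin-2-one
Conditions: TBSCl, imidazole, DMF, rt
Reagents that add atoms: tert-butyldimethylsilyl chloride, CC(C)(C)[Si](C)(C)Cl
Why: Standard silylation of a primary alcohol; the neutral conditions avoid retro-aldol loss of formaldehyde and leave C7 untouched.

Step 4
Reactants: 6 (S)-4-benzyl-3-[(R)-2-{[(tert-butyldimethylsilyl)oxy]methyl}-3-methylbutanoyl]oxazolidin-2-one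
Product: 7 (S)-2-{[(tert-butyldimethylsilyl)oxy]methyl}-3-methylbutan-1-ol
Conditions: LiBH4, MeOH (1 equiv), Et2O, 0 °C
Reagents that add atoms: none
Why: Reductive cleavage of the imide to the primary alcohol with recovery of auxiliary 1; hydride conditions do not enolise C7 (the S descriptor reflects only the changed substituent priorities).

Step 5
Reactants: 7 (S)-2-{[(tert-butyldimethylsilyl)oxy]methyl}-3-methylbutan-1-ol
Product: 8 (R)-2-{[(tert-butyldimethylsilyl)oxy]methyl}-3-methylbutanal
Conditions: Dess–Martin periodinane, NaHCO3, CH2Cl2, 0 °C to rt; used without storage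
Reagents that add atoms: none
Why: Buffered Dess–Martin oxidation is non-basic, so the α-stereocenter and the β-silyloxy group of the aldehyde should survive.

Step 6
Reactants: 9 2-bromopropene
Product: 10 isopropenylmagnesium bromide (prop-1-en-2-ylmagnesium bromide), solution in 2-methyltetrahydrofuran
Conditions: Mg turnings, I2 (cat.), 2-methyltetrahydrofuran, 40 °C; titrated before use
Reagents that add atoms: magnesium, [Mg]
Why: Ordinary Grignard formation from an alkenyl bromide; the weakly coordinating ether is chosen because it is compatible with the copper-catalysed step.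

Step 7
Reactants: 11 cyclopent-2-en-1-one; 10 isopropenylmagnesium bromide; 8 (R)-2-{[(tert-butyldimethylsilyl)oxy]methyl}-3-methylbutanal
Product: 13 (2R,3R)-2-[(1S,2R)-2-{[(tert-butyldimethylsilyl)oxy]methyl}-1-hydroxy-3-methylbutyl]-3-(prop-1-en-2-yl)cyclopentan-1-one, via BrMg enolate 12 (not isolated)
Conditions: CuBr·SMe2 (5 mol %), (R)-1-[(SP)-2-(diphenylphosphino)ferrocenyl]ethyldicyclohexylphosphine (6 mol %, antipode as in the remark), 10 (1.1 equiv), t-BuOMe, −78 °C, 11 (1.2 equiv) added slowly; then 8 (1.0 equiv), −78 °C; aq. NH4Cl at −78 °C
Reagents that add atoms: none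
Why: The monovalent copper–diphosphine complex is alkenylated by 10, binds the enone as a π-complex and transfers the isopropenyl group to C1 by oxidative addition and reductive elimination, releasing the regiodefined magnesium enolate 12, which then adds to aldehyde 8 at C5. The closest known reaction type is the copper-catalysed asymmetric conjugate addition of Grignard reagents to cyclic enones with aldol capture of the enolate, the three-component coupling familiar from prostaglandin-type cyclopentanones. No ring is closed in this step. C1 is set by the chiral ligand, which exposes one enantioface of the enone β-carbon. C5 is set by the substrate, because the aldehyde approaches the enolate carbon on the face opposite the adjacent isopropenyl group, giving the 2,3-trans ketone. C6 is not controlled and need not be, since its oxygen is removed in step 9, and C7 is carried in from 8. The step needs 1,4- rather than 1,2-addition (secured by copper catalysis at low temperature), no free Grignard reagent when 8 is added (secured by a slight excess of 11 over 10), and aldol addition faster than proton transfer from the α-branched aldehyde (secured by the hindered α-hydrogen and −78 °C). Because 8 is a single enantiomer, any product from the minor C1 enantiomer is a diastereomer and can be removed by chromatography at 15.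

Step 8
Reactants: 13 (2R,3R)-2-[(1S,2R)-2-{[(tert-butyldimethylsilyl)oxy]methyl}-1-hydroxy-3-methylbutyl]-3-(prop-1-en-2-yl)cyclopentan-1-one
Product: 14 O-phenyl thiocarbonate of 13 at the C6 oxygen (all configurations as in 13)
Conditions: PhOC(S)Cl, pyridine, DMAP (cat.), CH2Cl2, 0 °C to rt
Reagents that add atoms: O-phenyl chlorothionoformate, S=C(Cl)Oc1ccccc1
Why: Thioacylation of the secondary alcohol under weakly basic conditions (first half of a Barton–McCombie deoxygenation); pyridine is too weak a base to drive retro-aldol cleavage at this temperature.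

Step 9
Reactants: 14 O-phenyl thiocarbonate of 13
Product: 15 (2S,3R)-2-[(R)-2-{[(tert-butyldimethylsilyl)oxy]methyl}-3-methylbutyl]-3-(prop-1-en-2-yl)cyclopentan-1-one
Conditions: Bu3SnH, AIBN (cat.), toluene, 90 °C
Reagents that add atoms: none
Why: Barton–McCombie radical deoxygenation; the C6 radical could reach the isopropenyl group only through 4-exo or 5-endo closure, so hydrogen transfer from the stannane should win, and C5 keeps the thermodynamically preferred trans arrangement.

Step 10
Reactants: 15 (2S,3R)-2-[(R)-2-{[(tert-butyldimethylsilyl)oxy]methyl}-3-methylbutyl]-3-(prop-1-en-2-yl)cyclopentan-1-one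
Product: 16 (2S,3R)-2-[(R)-2-(hydroxymethyl)-3-methylbutyl]-3-(prop-1-en-2-yl)cyclopentan-1-one
Conditions: HF·pyridine, pyridine, THF, 0 °C to rt
Reagents that add atoms: none
Why: Buffered fluoride cleavage of the primary silyl ether; the δ-hydroxy ketone may sit partly as its cyclic hemiketal, which reopens in the next step.

Step 11
Reactants: 16 (2S,3R)-2-[(R)-2-(hydroxymethyl)-3-methylbutyl]-3-(prop-1-en-2-yl)cyclopentan-1-one
Product: 17 (R)-3-methyl-2-{[(1S,5R)-2-oxo-5-(prop-1-en-2-yl)cyclopentyl]methyl}butanal
Conditions: Dess–Martin periodinane, NaHCO3, CH2Cl2, 0 °C to rt; used directly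
Reagents that add atoms: none
Why: Non-basic oxidation of the primary alcohol to the C8 aldehyde without epimerising C7 or C5.

Step 12
Reactants: 17 (R)-3-methyl-2-{[(1S,5R)-2-oxo-5-(prop-1-en-2-yl)cyclopentyl]methyl}butanal
Product: 18 (1R,5S,7R,8R)-8-hydroxy-15-norguai-10(14)-en-4-one, that is (3aR,6R,7R,8aS)-6-hydroxy-4-methylidene-7-(propan-2-yl)octahydroazulen-1(2H)-one
Conditions: Me2AlCl (2.2 equiv), CH2Cl2 (0.01 M), −78 to −20 °C; aq. potassium sodium tartrate
Reagents that add atoms: none
Why: Lewis-acid-promoted type 2 carbonyl-ene cyclisation: the terminal alkene carbon C9 attacks the aluminium-complexed aldehyde (both alkene carbons end up in the seven-membered ring) and a C14 hydrogen passes to oxygen, giving the exocyclic methylene; C8 should form with the isopropyl group pseudo-equatorial and anti to the incoming C9 and the complexed oxygen pseudo-axial, which places the hydroxyl cis to the isopropyl group, and the aldehyde is far more reactive than the C4 ketone.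

Step 13
Reactants: 18 (1R,5S,7R,8R)-8-hydroxy-15-norguai-10(14)-en-4-one
Product: 19 (1R,5S,7R,8R)-8-(triethylsilyloxy)-15-norguai-10(14)-en-4-one
Conditions: Et3SiCl, imidazole, DMAP (cat.), DMF, 0 °C to rt
Reagents that add atoms: chlorotriethylsilane, CC[Si](CC)(CC)Cl
Why: Silyl protection of the C8 hydroxyl so that only the ketone reacts with base and triflating agent in the next step; the conditions do not enolise C5.

Step 14
Reactants: 19 (1R,5S,7R,8R)-8-(triethylsilyloxy)-15-norguai-10(14)-en-4-one
Product: 21 (1R,5S,7R,8R)-8-(triethylsilyloxy)-15-norguaia-3,10(14)-dien-4-yl trifluoromethanesulfonate, via potassium enolate 20 (not isolated)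
Conditions: KN(SiMe3)2, THF, −78 °C; then PhNTf2, −78 to −20 °C
Reagents that add atoms: N-phenylbis(trifluoromethanesulfonimide), O=S(=O)(N(c1ccccc1)S(=O)(=O)C(F)(F)F)C(F)(F)F
Why: A hindered amide base removes the less substituted C3 proton under kinetic control, so O-triflation fixes the double bond at C3=C4 and the ring-fusion center C5 is not deprotonated.

Step 15
Reactants: 21 (1R,5S,7R,8R)-8-(triethylsilyloxy)-15-norguaia-3,10(14)-dien-4-yl trifluoromethanesulfonate
Product: 22 (1R,5S,7R,8R)-8-(triethylsilyloxy)guaia-3,10(14)-diene
Conditions: Me2Zn, Pd(PPh3)4 (5 mol %), THF, 0 °C to rt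
Reagents that add atoms: dimethylzinc, C[Zn]C
Why: Negishi-type cross-coupling of an enol triflate with a methylzinc reagent installs C15; transmetalation is faster than any strained insertion into the exocyclic alkene.

Step 16
Reactants: 22 (1R,5S,7R,8R)-8-(triethylsilyloxy)guaia-3,10(14)-diene
Product: 23 (1R,5S,7R,8R)-guaia-3,10(14)-dien-8-ol
Conditions: Bu4NF, THF, 0 °C to rt
Reagents that add atoms: none
Why: Fluoride cleavage of the triethylsilyl ether under non-acidic conditions, so neither alkene migrates.

Step 17
Reactants: 23 (1R,5S,7R,8R)-guaia-3,10(14)-dien-8-ol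
Product: 24 (1R,5S,7R,8R,10S)-10,14-epoxyguai-3-en-8-ol (spiro-epoxide, oxygen cis to the C8 hydroxyl)
Conditions: VO(acac)2 (5 mol %), t-BuOOH (decane solution), CH2Cl2, 0 °C to rt
Reagents that add atoms: tert-butyl hydroperoxide, CC(C)(C)OO
Why: Vanadium-catalysed hydroxyl-directed epoxidation of a homoallylic alcohol: the vanadate ester of the C8 oxygen delivers the peroxide oxygen to the face of C10=C14 on which C8–O lies, setting C10, while the C3=C4 alkene has no hydroxyl within reach and reacts far more slowly with this reagent.

Step 18
Reactants: 24 (1R,5S,7R,8R,10S)-10,14-epoxyguai-3-en-8-ol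
Product: 25 (1R,5S,7R,8R,10S)-guai-3-ene-8,10-diol
Conditions: LiAlH4, THF, 0 to 40 °C; aqueous NaOH work-up
Reagents that add atoms: none
Why: Hydride opens the 1,1-disubstituted epoxide by SN2 attack at the unsubstituted C14, turning it into the C14 methyl and leaving the C10–O bond and its configuration intact; the isolated alkene is inert.

Step 19
Reactants: 25 (1R,5S,7R,8R,10S)-guai-3-ene-8,10-diol; 26 3,4-dimethoxybenzoyl chloride
Product: 27 (1R,5S,7R,8R,10S)-10-hydroxyguai-3-en-8-yl 3,4-dimethoxybenzoate
Conditions: 26, pyridine, DMAP (0.2 equiv), CH2Cl2, 0 °C to rt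
Reagents that add atoms: none
Why: DMAP-catalysed acylation selects the secondary C8 hydroxyl; the tertiary C10 hydroxyl does not react at room temperature.

Step 20
Reactants: 27 (1R,5S,7R,8R,10S)-10-hydroxyguai-3-en-8-yl 3,4-dimethoxybenzoate
Product: 28 (1R,3R,4S,5S,7R,8R,10S)-3,4-epoxy-10-hydroxyguaian-8-yl 3,4-dimethoxybenzoate (target)
Conditions: dimethyldioxirane (acetone solution), acetone, −20 to 0 °C
Reagents that add atoms: dimethyldioxirane, CC1(C)OO1
Why: Electrophilic epoxidation of the only remaining alkene under neutral conditions; the trans fusion holds C1 out of the alkene plane toward the H-1 face, so H-5 and one C2 hydrogen stand pseudo-axial on the other face and the oxidant should add anti to them (torsional steering) and away from the C10 carbinol, setting C3 and C4, while acetone as solvent damps hydrogen-bond delivery from the C10 hydroxyl.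

## Compound list

1 | (S)-4-benzyloxazolidin-2-one | O=C1N[C@@H](Cc2ccccc2)CO1 | starting material
2 | 3-methylbutanoyl chloride (isovaleryl chloride) | CC(C)CC(Cl)=O | starting material
3 | (S)-4-benzyl-3-(3-methylbutanoyl)oxazolidin-2-one | CC(C)CC(=O)N1C(=O)OC[C@@H]1Cc1ccccc1 | intermediate
4 | Cl3Ti (Z)-enolate of 3 | CC(C)/C=C(\O[Ti](Cl)(Cl)Cl)N1C(=O)OC[C@@H]1Cc1ccccc1 | intermediate (not isolated)
5 | (S)-4-benzyl-3-[(R)-2-(hydroxymethyl)-3-methylbutanoyl]oxazolidin-2-one | O=C(N1C(=O)OC[C@@H]1Cc1ccccc1)[C@H](C(C)C)CO | intermediate
6 | (S)-4-benzyl-3-[(R)-2-{[(tert-butyldimethylsilyl)oxy]methyl}-3-methylbutanoyl]oxazolidin-2-one | O=C(N1C(=O)OC[C@@H]1Cc1ccccc1)[C@H](C(C)C)CO[Si](C)(C)C(C)(C)C | intermediate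
7 | (S)-2-{[(tert-butyldimethylsilyl)oxy]methyl}-3-methylbutan-1-ol | OC[C@H](C(C)C)CO[Si](C)(C)C(C)(C)C | intermediate
8 | (R)-2-{[(tert-butyldimethylsilyl)oxy]methyl}-3-methylbutanal | O=C[C@H](C(C)C)CO[Si](C)(C)C(C)(C)C | intermediate
9 | 2-bromopropene | CC(Br)=C | starting material
10 | isopropenylmagnesium bromide | CC(=C)[Mg]Br | intermediate
11 | cyclopent-2-en-1-one | O=C1C=CCC1 | starting material
12 | bromomagnesium (R)-3-(prop-1-en-2-yl)cyclopent-1-en-1-olate | CC(=C)[C@@H]1CCC(O[Mg]Br)=C1 | intermediate (not isolated)
13 | (2R,3R)-2-[(1S,2R)-2-{[(tert-butyldimethylsilyl)oxy]methyl}-1-hydroxy-3-methylbutyl]-3-(prop-1-en-2-yl)cyclopentan-1-one | CC(=C)[C@@H]1CCC(=O)[C@H]1[C@@H](O)[C@H](C(C)C)CO[Si](C)(C)C(C)(C)C | intermediate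
14 | O-phenyl thiocarbonate of 13 at the C6 oxygen | CC(=C)[C@@H]1CCC(=O)[C@H]1[C@@H](OC(=S)Oc1ccccc1)[C@H](C(C)C)CO[Si](C)(C)C(C)(C)C | intermediate
15 | (2S,3R)-2-[(R)-2-{[(tert-butyldimethylsilyl)oxy]methyl}-3-methylbutyl]-3-(prop-1-en-2-yl)cyclopentan-1-one | CC(=C)[C@@H]1CCC(=O)[C@H]1C[C@H](C(C)C)CO[Si](C)(C)C(C)(C)C | intermediate
16 | (2S,3R)-2-[(R)-2-(hydroxymethyl)-3-methylbutyl]-3-(prop-1-en-2-yl)cyclopentan-1-one | CC(=C)[C@@H]1CCC(=O)[C@H]1C[C@H](C(C)C)CO | intermediate
17 | (R)-3-methyl-2-{[(1S,5R)-2-oxo-5-(prop-1-en-2-yl)cyclopentyl]methyl}butanal | CC(=C)[C@@H]1CCC(=O)[C@H]1C[C@H](C(C)C)C=O | intermediate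
18 | (1R,5S,7R,8R)-8-hydroxy-15-norguai-10(14)-en-4-one | O[C@@H]1CC(=C)[C@@H]2CCC(=O)[C@H]2C[C@@H]1C(C)C | intermediate
19 | (1R,5S,7R,8R)-8-(triethylsilyloxy)-15-norguai-10(14)-en-4-one | CC[Si](CC)(CC)O[C@@H]1CC(=C)[C@@H]2CCC(=O)[C@H]2C[C@@H]1C(C)C | intermediate
20 | potassium C3=C4 enolate of 19 | CC[Si](CC)(CC)O[C@@H]1CC(=C)[C@@H]2CC=C([O-])[C@H]2C[C@@H]1C(C)C.[K+] | intermediate (not isolated)
21 | (1R,5S,7R,8R)-8-(triethylsilyloxy)-15-norguaia-3,10(14)-dien-4-yl trifluoromethanesulfonate | CC[Si](CC)(CC)O[C@@H]1CC(=C)[C@@H]2CC=C(OS(=O)(=O)C(F)(F)F)[C@H]2C[C@@H]1C(C)C | intermediate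
22 | (1R,5S,7R,8R)-8-(triethylsilyloxy)guaia-3,10(14)-diene | CC[Si](CC)(CC)O[C@@H]1CC(=C)[C@@H]2CC=C(C)[C@H]2C[C@@H]1C(C)C | intermediate
23 | (1R,5S,7R,8R)-guaia-3,10(14)-dien-8-ol | O[C@@H]1CC(=C)[C@@H]2CC=C(C)[C@H]2C[C@@H]1C(C)C | intermediate
24 | (1R,5S,7R,8R,10S)-10,14-epoxyguai-3-en-8-ol | O[C@@H]1C[C@]2(OC2)[C@@H]3CC=C(C)[C@H]3C[C@@H]1C(C)C | intermediate
25 | (1R,5S,7R,8R,10S)-guai-3-ene-8,10-diol | O[C@@H]1C[C@](C)(O)[C@@H]2CC=C(C)[C@H]2C[C@@H]1C(C)C | intermediate
26 | 3,4-dimethoxybenzoyl chloride | COc1ccc(C(Cl)=O)cc1OC | starting material
27 | (1R,5S,7R,8R,10S)-10-hydroxyguai-3-en-8-yl 3,4-dimethoxybenzoate | COc1ccc(C(=O)O[C@@H]2C[C@](C)(O)[C@@H]3CC=C(C)[C@H]3C[C@@H]2C(C)C)cc1OC | intermediate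
28 | (1R,3R,4S,5S,7R,8R,10S)-3,4-epoxy-10-hydroxyguaian-8-yl 3,4-dimethoxybenzoate | COc1ccc(C(=O)O[C@@H]2C[C@](C)(O)[C@@H]3C[C@H]4O[C@@]4(C)[C@H]3C[C@@H]2C(C)C)cc1OC | target

## Step count and least certain steps

Total: 20 steps. Longest linear sequence: 19 steps (steps 1–5 and 7–20); step 6 is a one-step branch.

Step 7 (key step). Most likely to go wrong: incomplete enantioface discrimination when an sp2 Grignard reagent adds to the small, flat cyclopentenone, together with 1,2-addition, attack of unreacted Grignard reagent on the aldehyde, and proton transfer from the aldehyde to the enolate that would erode C7. Fallback: the two bond formations are separated. Setting out from 11 and 10, the conjugate addition is run with the same catalyst and the enolate is quenched with Me3SiCl and Et3N to give the silyl enol ether (R)-trimethyl{[3-(prop-1-en-2-yl)cyclopent-1-en-1-yl]oxy}silane F1, which is isolated and freed of magnesium salts and unreacted Grignard reagent. F1 is then joined to 8 in a Mukaiyama aldol reaction (BF3·OEt2, CH2Cl2, −78 °C), which again attacks trans to the isopropenyl group and returns to 13 without a basic enolate ever meeting the aldehyde.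

Step 12. Most likely to go wrong: poor control of the C8 configuration in the seven-membered transition state, with hydrogen transfer from C1 instead of C14 and Lewis-acid-induced aldol closure between C3 and C8 as minor competing processes. Fallback: setting out from 17, if the cyclisation gives mainly the C8 epimer (1R,5S,7R,8S)-8-hydroxy-15-norguai-10(14)-en-4-one F2, this alcohol is inverted by a Mitsunobu reaction (4-nitrobenzoic acid, PPh3, diisopropyl azodicarboxylate, THF), the classical remedy for an equatorial alcohol next to an isopropyl group, to give (1R,5S,7R,8R)-4-oxo-15-norguai-10(14)-en-8-yl 4-nitrobenzoate F3. Brief methanolysis (K2CO3, MeOH, 0 °C) then returns to 18.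

Step 20. Most likely to go wrong: attack on the wrong face of C3=C4, because the two faces of ring A differ only by pseudo-axial hydrogens and the C10 hydroxyl can deliver the oxidant by hydrogen bonding. Fallback: the stereochemically complementary halohydrin route. Setting out from 27, N-bromosuccinimide in aqueous THF at 0 °C puts bromine on the face the oxidant preferred and water on C4 from the other face, giving (1R,3S,4S,5S,7R,8R,10S)-3-bromo-4,10-dihydroxyguaian-8-yl 3,4-dimethoxybenzoate F4. Ring closure with 1,8-diazabicyclo[5.4.0]undec-7-ene in CH2Cl2 inverts C3 and gives 28. Whichever face electrophiles prefer, one of the two procedures leads to the target.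

Step 8 (with step 9). Most likely to go wrong: base-induced elimination or retro-aldol cleavage of the β-hydroxy ketone during thioacylation of the hindered C6 hydroxyl. Fallback: the elimination is made deliberate. Setting out from 13, MeSO2Cl and Et3N (CH2Cl2, −20 °C) give the mesylate F5, which 1,8-diazabicyclo[5.4.0]undec-7-ene converts at 0 °C into the (E)-alkylidene ketone (S,E)-2-[(S)-2-{[(tert-butyldimethylsilyl)oxy]methyl}-3-methylbutylidene]-3-(prop-1-en-2-yl)cyclopentan-1-one F6. Conjugate reduction with [(Ph3P)CuH]6 (monovalent copper hydride) in wet toluene, followed by protonation to the more stable trans ketone, returns to 15. The exposure of F6 to base must be short, because double-bond migration into the ring would destroy C1.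

Step 17. Most likely to go wrong: insufficient facial delivery to the exocyclic alkene in the flexible seven-membered ring, or competing oxidation of C3=C4. Fallback: the C10–O bond is formed through a tether that can only give the cis-1,3 relationship. Setting out from 23, Boc2O and DMAP give tert-butyl (1R,5S,7R,8R)-guaia-3,10(14)-dien-8-yl carbonate F7. IBr in toluene at −80 °C then closes the carbonate oxygen onto C10 to give the cyclic 8,10-carbonate of (1R,5S,7R,8R,10S)-14-iodoguai-3-ene-8,10-diol F8. Bu3SnH with AIBN removes the iodine to give the cyclic 8,10-carbonate of 25 F9, and K2CO3 in MeOH returns to 25.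

## Further compounds

F1 | step 7 | (R)-trimethyl{[3-(prop-1-en-2-yl)cyclopent-1-en-1-yl]oxy}silane | CC(=C)[C@@H]1CCC(O[Si](C)(C)C)=C1
F2 | step 12 | (1R,5S,7R,8S)-8-hydroxy-15-norguai-10(14)-en-4-one | O[C@H]1CC(=C)[C@@H]2CCC(=O)[C@H]2C[C@@H]1C(C)C
F3 | step 12 | (1R,5S,7R,8R)-4-oxo-15-norguai-10(14)-en-8-yl 4-nitrobenzoate | O=C(O[C@@H]1CC(=C)[C@@H]2CCC(=O)[C@H]2C[C@@H]1C(C)C)c1ccc(cc1)[N+](=O)[O-]
F4 | step 20 | (1R,3S,4S,5S,7R,8R,10S)-3-bromo-4,10-dihydroxyguaian-8-yl 3,4-dimethoxybenzoate | COc1ccc(C(=O)O[C@@H]2C[C@](C)(O)[C@@H]3C[C@H](Br)[C@@](C)(O)[C@H]3C[C@@H]2C(C)C)cc1OC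
F5 | step 8 | methanesulfonate of 13 at the C6 oxygen | CC(=C)[C@@H]1CCC(=O)[C@H]1[C@@H](OS(C)(=O)=O)[C@H](C(C)C)CO[Si](C)(C)C(C)(C)C
F6 | step 8 | (S,E)-2-[(S)-2-{[(tert-butyldimethylsilyl)oxy]methyl}-3-methylbutylidene]-3-(prop-1-en-2-yl)cyclopentan-1-one | CC(=C)[C@@H]1CCC(=O)/C1=C/[C@H](C(C)C)CO[Si](C)(C)C(C)(C)C
F7 | step 17 | tert-butyl (1R,5S,7R,8R)-guaia-3,10(14)-dien-8-yl carbonate | CC(C)(C)OC(=O)O[C@@H]1CC(=C)[C@@H]2CC=C(C)[C@H]2C[C@@H]1C(C)C
F8 | step 17 | cyclic 8,10-carbonate of (1R,5S,7R,8R,10S)-14-iodoguai-3-ene-8,10-diol | O=C1O[C@@H]2C[C@](CI)(O1)[C@@H]3CC=C(C)[C@H]3C[C@@H]2C(C)C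
F9 | step 17 | cyclic 8,10-carbonate of (1R,5S,7R,8R,10S)-guai-3-ene-8,10-diol | O=C1O[C@@H]2C[C@](C)(O1)[C@@H]3CC=C(C)[C@H]3C[C@@H]2C(C)C
A1 | alternative 1 | (1R,5S,7R)-9-bromo-9,10-secoguai-3-ene-8,10-dione | BrCC(=O)[C@@H](C(C)C)C[C@@H]1C(C)=CC[C@H]1C(C)=O
A2 | alternative 1 | (1R,5S,7R,10S)-10-hydroxyguai-3-en-8-one | O=C1C[C@](C)(O)[C@@H]2CC=C(C)[C@H]2C[C@@H]1C(C)C
A3 | alternative 2 | 1,1-bis(benzyloxy)-2-[2-ethenyl-5-isopropyl-4-(triisopropylsilyloxy)-2-(trimethylsilyloxy)cyclohexyl]propane (C4, C5, C7, C8 as in A4; vinyl trans to the acetal chain) | C=C[C@@]1(O[Si](C)(C)C)C[C@@H](O[Si](C(C)C)(C(C)C)C(C)C)[C@@H](C(C)C)C[C@@H]1[C@H](C)C(OCc1ccccc1)OCc1ccccc1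
A4 | alternative 2 | 3-benzyloxy-8-(triisopropylsilyloxy)-14-norguaian-10-one, trans-fused | c1ccccc1CO[C@H]1C[C@H]2C(=O)C[C@@H](O[Si](C(C)C)(C(C)C)C(C)C)[C@@H](C(C)C)C[C@@H]2[C@@H]1C
A5 | alternative 3 | (5R,6R)-6-[(tert-butyldimethylsilyl)oxy]-5-isopropylcyclohept-2-en-1-one | O=C1C=CC[C@H](C(C)C)[C@H](O[Si](C)(C)C(C)(C)C)C1
A6 | alternative 3 | 3-acetoxy-2-[(trimethylsilyl)methyl]but-1-ene | CC(OC(C)=O)C(=C)C[Si](C)(C)C
A7 | alternative 3 | 3-methylidene-8-(tert-butyldimethylsilyloxy)-14-norguaian-10-one, trans-fused | C=C1C[C@H]2C(=O)C[C@@H](O[Si](C)(C)C(C)(C)C)[C@@H](C(C)C)C[C@@H]2[C@@H]1C
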